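**Retrosynthetic overview**
1. Target ⇒ (deprotection, C8' oxidation) a 1,3-diol ⇒ C7'–C8' cut: C30 apo-ynal 12 plus the β-lithioalkoxide 13 from spiro-epoxide 4 (umpolung aldol; C6' is carried in by the oxirane).
2. 12 ⇒ C6–C7 Sonogashira cut: enol triflate 9 plus C21 ynal 11; 11 ⇒ one-carbon homologation of one end of symmetric C20 crocetin dialdehyde 10 (two-directional desymmetrisation, all seven E-alkenes bought).
3. 9 ⇒ ketoisophorone 5 (asymmetric transfer hydrogenation sets C3; conjugate reduction and enolate triflation).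
4. 4 ⇒ (R)-levodione 1 (C5' from the chiral pool; ketal, methylenation, face-selective epoxidation sets C6').
5. Rings: both six-membered rings are bought and no carbocycle is built; the only ring made is the oxirane (step 3), which is opened again in step 9.

Assumption: the SMILES is read as (3S,5'R,6'R), all-E, with the 6'-OH cis to the 5'-methyl; all-E crocetin dialdehyde, (6R)-levodione and ketoisophorone are taken as commercial.

**Step 1**
Reactants: 1 (6R)-2,2,6-trimethylcyclohexane-1,4-dione
Product: 2 (9R)-7,7,9-trimethyl-1,4-dioxaspiro[4.5]decan-8-one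
Conditions: ethylene glycol (1.2 equiv), pyridinium p-toluenesulfonate (cat.), benzene, reflux, Dean–Stark
Reagents that add atoms: ethylene glycol, OCCO
Why: acid-catalysed acetalisation is chemoselective for the unhindered C4 carbonyl because the C1 carbonyl is flanked by three methyl groups, and the weak acid does not enolise C1, so the C6 stereocentre is kept.

**Step 2**
Reactants: 2 (9R)-7,7,9-trimethyl-1,4-dioxaspiro[4.5]decan-8-one
Product: 3 (9R)-7,7,9-trimethyl-8-methylidene-1,4-dioxaspiro[4.5]decane
Conditions: Cp2TiMe2 (3 equiv), toluene, 75 °C, dark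
Reagents that add atoms: dimethyltitanocene, C[Ti](C)(C1C=CC=C1)C1C=CC=C1
Why: Petasis methylenation (titanocene methylidene, [2+2] then cycloreversion) is non-basic and works on hindered, epimerisable ketones, so C=O becomes C=CH2 without touching the adjacent stereocentre or the ketal.

**Step 3**
Reactants: 3 (9R)-7,7,9-trimethyl-8-methylidene-1,4-dioxaspiro[4.5]decane
Product: 4 spiro-epoxide (3R,12R)-4,4,12-trimethyl-1,7,10-trioxadispiro[2.2.4.2]dodecane (oxirane O cis to the secondary methyl)
Conditions: m-chloroperbenzoic acid (1.3 equiv), NaHCO3 (3 equiv), CH2Cl2, 0 °C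
Reagents that add atoms: m-chloroperbenzoic acid, OOC(=O)c1cccc(Cl)c1
Why: Prilezhaev epoxidation of the chair with the secondary methyl equatorial takes place on the face opposite the axial methyl of the gem-dimethyl group, which puts the oxirane oxygen axial and cis to the secondary methyl and so sets the future C6' as R (minor epimer removed by chromatography).

**Step 4**
Reactants: 5 2,6,6-trimethylcyclohex-2-ene-1,4-dione (ketoisophorone)
Product: 6 (4R)-4-hydroxy-2,6,6-trimethylcyclohex-2-en-1-one
Conditions: RuCl[(1R,2R)-TsNCHPhCHPhNH2](p-cymene) (0.5 mol %), KOH (1 mol %), 2-propanol, 25 °C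
Reagents that add atoms: none
Why: Noyori asymmetric transfer hydrogenation reduces only the unhindered C4 carbonyl (C1 is shielded by the gem-dimethyl group), and the (R,R) ligand is expected to give the 4R alcohol with the alkenyl arm in the role of the aryl group of the CH/π model (sense to be confirmed by optical rotation); this centre becomes C3 (S) of the target.

**Step 5**
Reactants: 6 (4R)-4-hydroxy-2,6,6-trimethylcyclohex-2-en-1-one
Product: 7 (4R)-2,6,6-trimethyl-4-(triethylsilyloxy)cyclohex-2-en-1-one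
Conditions: Et3SiCl (1.2 equiv), imidazole (2 equiv), DMF, 0 → 20 °C
Reagents that add atoms: chlorotriethylsilane, CC[Si](Cl)(CC)CC
Why: standard silylation of a secondary alcohol gives an ether that survives hydride, base, palladium and organolithium steps yet falls off in the final dilute-acid step.

**Step 6**
Reactants: 7 (4R)-2,6,6-trimethyl-4-(triethylsilyloxy)cyclohex-2-en-1-one
Product: 9 (4S)-2,6,6-trimethyl-4-(triethylsilyloxy)cyclohex-1-en-1-yl trifluoromethanesulfonate, via lithium enolate 8 (not isolated)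
Conditions: LiBH(s-Bu)3 (1.05 equiv), THF, −78 °C; then PhNTf2 (1.2 equiv), −78 → 0 °C; H2O
Reagents that add atoms: N-phenylbis(trifluoromethanesulfonimide), O=S(=O)(N(c1ccccc1)S(=O)(=O)C(F)(F)F)C(F)(F)F
Why: the bulky borohydride adds 1,4 to the β-unsubstituted enone whose carbonyl is shielded (conjugate reduction) and the regiodefined tetrasubstituted enolate is O-triflated; the carbinol centre is untouched and its descriptor changes from R to S only because the CIP ranking of the ring arms changes.

**Step 7**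
Reactants: 10 crocetin dialdehyde (all-E 2,6,11,15-tetramethylhexadeca-2,4,6,8,10,12,14-heptaenedial, 3 equiv)
Product: 11 (2E,4E,6E,8E,10E,12E,14E)-2,6,11,15-tetramethylheptadeca-2,4,6,8,10,12,14-heptaen-16-ynal
Conditions: Me3SiCHN2 (1.0 equiv), LiN(iPr)2 (1.0 equiv), THF, −78 °C; add to 10 in THF, −78 → 0 °C; H2O; recover 10
Reagents that add atoms: trimethylsilyldiazomethane, C[Si](C)(C)C=[N+]=[N-]
Why: Colvin homologation (addition of the lithiated silyldiazomethane, Peterson elimination to a diazoalkene, loss of N2 and 1,2-H shift of the alkylidene carbene) turns one formyl group into a terminal alkyne under aprotic conditions that avoid conjugate addition to the polyenal, and the excess of symmetric dialdehyde makes mono-reaction dominant.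

**Step 8**
Reactants: 11 C21 ynal; 9 (4S)-enol triflate (1.3 equiv)
Product: 12 (3S)-3-(triethylsilyloxy)-7,8-didehydro-8'-apo-β-caroten-8'-al
Conditions: Pd(PPh3)4 (5 mol %), CuI (10 mol %), Et3N (3 equiv), degassed DMF, 25–40 °C, dark
Reagents that add atoms: none
Why: Sonogashira coupling of a terminal alkyne with a hindered cyclohexenyl triflate forms the C6–C7 bond under mild amine conditions that leave the aldehyde, the silyl ether and the E-polyene intact.

**Step 9**
Reactants: 4 spiro-epoxide (2.5 equiv); 12 C30 apo-ynal (1.0 equiv)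
Product: 14 (3S,5'R,6'R,8'RS)-3',3'-(ethylenedioxy)-3-(triethylsilyloxy)-7,8-didehydro-5',6',7',8'-tetrahydro-β,β-carotene-6',8'-diol, via β-lithioalkoxide 13 (not isolated)
Conditions: lithium 4,4'-di-tert-butylbiphenylide (4.8 equiv, preformed 0.4 M in THF), 4, THF, −78 °C, 15 min; then 12, −78 °C, 30 min; H2O
Reagents that add atoms: none
Why: reductive lithiation of a 1,1-disubstituted epoxide by an arene radical anion cleaves the CH2–O bond to a β-lithioalkoxide that is stable at −78 °C and adds 1,2 to the α-methyl enal, the C6'–O bond is never broken so C6' keeps its configuration, the C8' carbinol mixture is erased in step 10, and the radical anion is kept below two equivalents per epoxide so none is left when the polyenal arrives.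

**Step 10**
Reactants: 14 1,3-diol
Product: 15 (3S,5'R,6'R)-3',3'-(ethylenedioxy)-6'-hydroxy-3-(triethylsilyloxy)-7,8-didehydro-5',6',7',8'-tetrahydro-β,β-caroten-8'-one
Conditions: MnO2 (activated, 20 equiv), CH2Cl2, 20 °C, dark
Reagents that add atoms: none
Why: allylic oxidation with MnO2 touches only the polyene-allylic secondary alcohol, the tertiary alcohol and silyl ether being inert, and gives the β-hydroxy enone under neutral conditions that cannot trigger retro-aldol cleavage.

**Step 11**
Reactants: 15 protected β-hydroxy enone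
Product: 16 (3S,5'R,6'R)-3,6'-dihydroxy-7,8-didehydro-5',6',7',8'-tetrahydro-β,β-carotene-3',8'-dione (CNP0128854.2)
Conditions: 1 M aq HCl/THF (1:5), 0 → 20 °C, argon, dark
Reagents that add atoms: water, O
Why: dilute aqueous acid hydrolyses the dioxolane of the unhindered ketone and the triethylsilyl ether in one operation (acetal hydrolysis and desilylation) at a temperature where the tertiary aldol and the all-E polyene survive, and no stereocentre is affected.

**Compound list**
1 | (6R)-2,2,6-trimethylcyclohexane-1,4-dione, (R)-levodione | O=C1[C@H](C)CC(=O)CC1(C)C | starting material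
2 | (9R)-7,7,9-trimethyl-1,4-dioxaspiro[4.5]decan-8-one | O=C1[C@H](C)CC2(OCCO2)CC1(C)C | intermediate
3 | (9R)-7,7,9-trimethyl-8-methylidene-1,4-dioxaspiro[4.5]decane | C=C1[C@H](C)CC2(OCCO2)CC1(C)C | intermediate
4 | (3R,12R)-4,4,12-trimethyl-1,7,10-trioxadispiro[2.2.4.2]dodecane, oxirane O cis to the secondary methyl | C1O[C@@]12[C@H](C)CC3(OCCO3)CC2(C)C | intermediate
5 | 2,6,6-trimethylcyclohex-2-ene-1,4-dione, ketoisophorone | O=C1C=C(C)C(=O)C(C)(C)C1 | starting material
6 | (4R)-4-hydroxy-2,6,6-trimethylcyclohex-2-en-1-one | O=C1C(C)(C)C[C@@H](O)C=C1C | intermediate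
7 | (4R)-2,6,6-trimethyl-4-(triethylsilyloxy)cyclohex-2-en-1-one | O=C1C(C)(C)C[C@@H](O[Si](CC)(CC)CC)C=C1C | intermediate
8 | lithium (4S)-2,6,6-trimethyl-4-(triethylsilyloxy)cyclohex-1-en-1-olate | CC1=C([O-])C(C)(C)C[C@@H](O[Si](CC)(CC)CC)C1.[Li+] | intermediate (not isolated)
9 | (4S)-2,6,6-trimethyl-4-(triethylsilyloxy)cyclohex-1-en-1-yl trifluoromethanesulfonate | CC1=C(OS(=O)(=O)C(F)(F)F)C(C)(C)C[C@@H](O[Si](CC)(CC)CC)C1 | intermediate
10 | crocetin dialdehyde, (2E,4E,6E,8E,10E,12E,14E)-2,6,11,15-tetramethylhexadeca-2,4,6,8,10,12,14-heptaenedial | O=C/C(C)=C/C=C/C(C)=C/C=C/C=C(C)/C=C/C=C(\C)C=O | starting material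
11 | (2E,4E,6E,8E,10E,12E,14E)-2,6,11,15-tetramethylheptadeca-2,4,6,8,10,12,14-heptaen-16-ynal | C#C/C(C)=C/C=C/C(C)=C/C=C/C=C(C)/C=C/C=C(\C)C=O | intermediate
12 | (3S)-3-(triethylsilyloxy)-7,8-didehydro-8'-apo-β-caroten-8'-al | CC1=C(C#C/C(C)=C/C=C/C(C)=C/C=C/C=C(C)/C=C/C=C(\C)C=O)C(C)(C)C[C@@H](O[Si](CC)(CC)CC)C1 | intermediate
13 | dilithium β-lithioalkoxide: (8R,9R)-8-(lithiomethyl)-7,7,9-trimethyl-1,4-dioxaspiro[4.5]decan-8-olate | [Li]C[C@@]1(O[Li])[C@H](C)CC2(OCCO2)CC1(C)C | intermediate (not isolated)
14 | (3S,5'R,6'R,8'RS)-3',3'-(ethylenedioxy)-3-(triethylsilyloxy)-7,8-didehydro-5',6',7',8'-tetrahydro-β,β-carotene-6',8'-diol | CC1=C(C#C/C(C)=C/C=C/C(C)=C/C=C/C=C(C)/C=C/C=C(\C)C(O)C[C@@]2(O)[C@H](C)CC3(OCCO3)CC2(C)C)C(C)(C)C[C@@H](O[Si](CC)(CC)CC)C1 | intermediate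
15 | (3S,5'R,6'R)-3',3'-(ethylenedioxy)-6'-hydroxy-3-(triethylsilyloxy)-7,8-didehydro-5',6',7',8'-tetrahydro-β,β-caroten-8'-one | CC1=C(C#C/C(C)=C/C=C/C(C)=C/C=C/C=C(C)/C=C/C=C(\C)C(=O)C[C@@]2(O)[C@H](C)CC3(OCCO3)CC2(C)C)C(C)(C)C[C@@H](O[Si](CC)(CC)CC)C1 | intermediate
16 | (3S,5'R,6'R)-3,6'-dihydroxy-7,8-didehydro-5',6',7',8'-tetrahydro-β,β-carotene-3',8'-dione | CC1=C(C#C/C(C)=C/C=C/C(C)=C/C=C/C=C(C)/C=C/C=C(\C)C(=O)C[C@@]2(O)[C@H](C)CC(=O)CC2(C)C)C(C)(C)C[C@@H](O)C1 | target

**Totals**
Total steps: 11. Longest linear sequence: 7 (steps 4, 5, 6, 8, 9, 10, 11, from ketoisophorone 5).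

**Three steps most likely to fail**

Step 9 (β-lithioalkoxide plus polyenal; the delicate organolithium may reduce or deprotonate the C30 aldehyde). The fallback sets out from 12 and 3 and comes back at 15. Aldehyde 12 is condensed with NH2OH·HCl in pyridine to the aldoxime F1. Chlorination with N-chlorosuccinimide and slow addition of Et3N in the presence of excess alkene 3 traps the nitrile oxide F2 as it forms. The [3+2] cycloaddition puts oxygen on the fully substituted carbon, on the same face the peracid uses, and gives the spiro-isoxazoline F3. Mo(CO)6 in wet MeCN at 70 °C then cleaves the N–O bond, and hydrolysis of the β-hydroxy imine gives 15.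

Step 3 (face selectivity of the epoxidation, which fixes C6'). The fallback sets out from 2 and comes back at 13. If oxygen goes mainly to the other face, the same facial bias makes a carbon nucleophile add in the correct sense. PhSCH2Li (thioanisole, n-BuLi, DABCO; CeCl3 added if enolisation intervenes) is therefore added to ketone 2 to give the β-hydroxy sulfide F4. Deprotonation with n-BuLi and reductive C–S cleavage with lithium 4,4'-di-tert-butylbiphenylide at −78 °C then gives the same β-lithioalkoxide 13, which continues through step 9.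

Step 7 (statistical mono-homologation of sparingly soluble 10).

**Further compounds**
F1 | step 9 | (3S)-3-(triethylsilyloxy)-7,8-didehydro-8'-apo-β-caroten-8'-al (E)-oxime | CC1=C(C#C/C(C)=C/C=C/C(C)=C/C=C/C=C(C)/C=C/C=C(\C)/C=N/O)C(C)(C)C[C@@H](O[Si](CC)(CC)CC)C1
F2 | step 9 | (3S)-3-(triethylsilyloxy)-7,8-didehydro-8'-apo-β-carotene-8'-nitrile N-oxide | CC1=C(C#C/C(C)=C/C=C/C(C)=C/C=C/C=C(C)/C=C/C=C(\C)C#[N+][O-])C(C)(C)C[C@@H](O[Si](CC)(CC)CC)C1
F3 | step 9 | (5'R,6'R)-spiro-isoxazoline from F2 and 3 (ring O on C6', ketal and silyl ether retained) | CC1=C(C#C/C(C)=C/C=C/C(C)=C/C=C/C=C(C)/C=C/C=C(\C)C2=NO[C@]3(C2)[C@H](C)CC4(OCCO4)CC3(C)C)C(C)(C)C[C@@H](O[Si](CC)(CC)CC)C1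
F4 | step 3 | (8R,9R)-7,7,9-trimethyl-8-[(phenylsulfanyl)methyl]-1,4-dioxaspiro[4.5]decan-8-ol | c1ccccc1SC[C@@]1(O)[C@H](C)CC2(OCCO2)CC1(C)C
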